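Target cannot appear except out of intermediate C, so watch that one concentration.

| setting | epsilon | eta | gamma |
|---|---|---|---|
| substrate | 25 mM | 25 mM | 25 mM |
| coupling partner | 100 mM | 100 mM | 100 mM |
| capture agent | 25.0 mM | 25.0 mM | 25.0 mM |
| temperature | 55 °C | 70 °C | 40 °C |
| time | 80 min | 80 min | 80 min |

    substrate + coupling partner → intermediate A (k1 = 1.2 /M/min, Ea1 = 70.0 kJ/mol)
    coupling partner + intermediate A → intermediate B (k2 = 2.5 /M/min, Ea2 = 45.0 kJ/mol)
    substrate + coupling partner → intermediate C (k3 = 0.40 /M/min, Ea3 = 67.0 kJ/mol)
    intermediate C → target (k4 = 0.0018 /min, Ea4 = 104 kJ/mol)
    intermediate B → side product (k5 = 0.015 /min, Ea5 = 102 kJ/mol)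
    capture agent + intermediate A → trapped intermediate (k6 = 0.39 /M/min, Ea6 = 77.0 kJ/mol)
    (constants at 40 °C)

- the constants hold at 40 °C; other temperatures follow from the activation energies

- the flask that comes out highest in amount of target, in percent of the substrate charged, or "all alike" when all lie within 1.5 percentage points (epsilon / eta / gamma / all alike)
- target at the end, in percent of the substrate charged, epsilon
- target at the end, in percent of the substrate charged, eta
- target at the end, in percent of the substrate charged, gamma

**The clock.** The rate of the step from intermediate C to target holds intermediate C and nothing else. It is first order, and this step is the rate-limiting step for target. Call its constant at flask temperature k. Keep the half-life of intermediate C, h = ln 2/k. In eta, correct k by the activation energy and get 11.7 min.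

**Temperature.** Turn this first. In gamma, h is 385 min. In epsilon, it is 62.0 min. Over 80 min, the fraction f of intermediate C passed on is 13.4% in gamma, 59.1% in epsilon and 99.1% in eta. Heat also moves s, the share of substrate sent to intermediate C. Both branches have the same order, so s = k(C branch)/(sum of both branch constants). It reads 25.0% in gamma, 24.0% in epsilon and 23.2% in eta.

**Time.** Count half-lives. Eta gets 6.83, so extra time adds little there, because its half-life is shorter than the run. Gamma gets 0.208, so time still pays there.

**Coupling partner.** Its charge of 100 mM exceeds the 50.0 mM that two equivalents on the substrate would take. It stands in both branch rates, so it cancels from s, and it is absent from h. In gamma, at its full charge, the two branches together give substrate a starting time constant of 6.25 min, which is shorter than h; this is not a clearing time.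

**Capture agent.** It meets intermediate A, past the branch. By hand it changes neither s nor h.

**Commit.** Take target as s times f: 3.35% in gamma, 14.2% in epsilon, 23.0% in eta. Treat these as upper marks, since they start intermediate C at time zero. Choose eta.

**The forecast.** It names eta, with 14% for epsilon, 23% for eta and 3.1% for gamma. Its ground: substrate feeds a branch that “caps the target at roughly 23–25% whatever happens” elsewhere. My gamma figure stands higher than its figure.

**The outcome.** The flasks give 13.9% in epsilon, 22.9% in eta and 3.04% in gamma, so eta leads and the forecast holds. Ten times the time would overturn its order: epsilon reaches 24.0%, more than eta's 23.2%. With h at 11.7 min, expect 0.203% of intermediate C left in eta; it reads 0.214%. Now take eta with 25 mM of coupling partner. h is unchanged, so intermediate C formed at the start falls to 0.874% of itself. That neighbour ends with 0.234% intermediate C beside 18.4% target.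

All constants are invented; the result is computed.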